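(The readings come from a simulation with constants of no real substance.)

1. At its first reading, 0.417 d, the north-west run already shows free monomer going two ways, and you can weigh them against each other.

| flask | free monomer | protic impurity | initiator | remark | time |
|---|---|---|---|---|---|
| south | 0.15 M | 0.015 M | 7.5 mM | run made earlier |  |
| north-west | 0.15 M | 0.060 M | 7.5 mM | run made earlier |  |
| north-east | 0.15 M | 0.030 M | 11 mM | run made earlier |  |
| flask | 0.15 M | 0.0300 M | 7.5 mM |  | 8.0 d |

- south (time / d: monomer in chains / %, free monomer / %): 0.417: 20.4, 69.6; 0.833: 35.9, 54.6; 1.25: 48.3, 41.3; 2.50: 70.8, 19.6; 5.00: 86.2, 4.2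
- north-west (time / d: monomer in chains / %, free monomer / %): 0.417: 17.8, 48.3; 1.25: 34.1, 25.5; 2.00: 44.1, 16.1; 3.00: 51.7, 9.1; 5.00: 57.6, 2.3
- north-east (time / d: monomer in chains / %, free monomer / %): 0.417: 23.0, 57.9; 0.833: 37.8, 42.0; 1.25: 49.1, 31.0; 2.50: 68.1, 12.1; 5.00: 78.7, 2.6

(each reading ± 0.5 percentage points)

- average number of monomer units in a chain (living and dead chains, two that joined counted as one) at 8.0 d
- part of the free monomer that has reacted at 8.0 d

- the average divides the monomer in chains by the number of chains, living and dead together; two radicals that join make one chain
- the earlier runs do not show the number of chains; that part of a forecast is a guess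

2. By the last reading of each run, free monomer plus monomer in chains falls short of the whole by about the charge of protic impurity, so each impurity seems to remove one free monomer. Suppose growth consumes free monomer as k[free monomer], with k held constant, and the impurity as kq[protic impurity][free monomer]. [free monomer] then cancels from their ratio: each impurity consumed is matched by K/[protic impurity] of monomer in chains, with K = k/kq. Summed, [monomer in chains] = K ln(1/fraction of impurity left).

3. At that first reading the shortfall leaves 15.3 % of the impurity, and 17.8 % is in chains. This gives a reading of 0.0142 M: the crossover concentration of protic impurity, where it and growth take free monomer equally fast.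

4. My reckoning for this flask: once its free monomer is nearly used, the rule leaves 0.0213 % of the impurity, so about 0.120 M of monomer ends in chains. The south run's pseudo-first-order constant, 0.613 d⁻¹, leaves 0.594 % free monomer at 8.0 d, so c is 99.4 %. The runs show no chain count, so I leave dp open.

5. The forecast gives c = 99.4 % and dp = 200, adding: “Chains are a guess”.

6. The flask gives:

    initiator → 2 initiating radical (k = 3.37 × 10⁻⁵ min⁻¹)
    free monomer + initiating radical → growing radical + monomer in chains (k = 48800 L mol⁻¹ s⁻¹)
    free monomer + growing radical → monomer in chains + growing radical, rate k3*[growing radical]*[free monomer] (k = 24200 L mol⁻¹ min⁻¹)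
    2 growing radical → dead chain (k = 1.40 × 10⁷ L mol⁻¹ s⁻¹)
    protic impurity + free monomer → quenched substrate (k = 0.0348 L mol⁻¹ min⁻¹)

Here c = 99.7 % and dp = 49.6. In this flask the step to quenched substrate ran early, with 98 % of its turnover up to 8.0 d done at 0.800 d against 41 % for growth. Growth ran on until, at 8.00 d, 79.7 % of the free monomer charged stood in chains, beside 0.00241 M of dead chain, 0.275 % of the charge still free and 0.0052 % of the impurity's own charge, against my 0.0213 %. A neighbour flask, alike but for 0.037 M of free monomer, kept 31 % of its impurity at 8.0 d, for which K gives 44.9 % of monomer in chains. That neighbour holds 44.0 %.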